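**Plan**

- The side chain is numbered C1' (OCH2) to C8' (lactone C=O); the last bond cut is O–Si of a triethylsilyl ether on the C7' hydroxyl.
- The main cut takes C3'–CH3 and C1'–C2' together: C1'–C3' is an E-trisubstituted alkene whose C3' methyl lies cis to the aryloxymethyl carbon C1', which is the pattern of a terminal alkyne (C2'≡C3') plus CH3 plus an ArOCH2 electrophile.
- This leaves a 5-propargyl-γ-butyrolactone and 7-(chloromethoxy)-8-methoxycoumarin; the lactone is cut at O–C8' (translactonisation of a dioxolanone) and at C4'–C5' (propargylation of a C5' aldehyde).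
- Forward: the γ-lactone (O, C5', C6', C7', C8') is the only ring built and is in place before the key step; the coumarin bicycle is bought and joined at the key step, which closes no ring; desilylation ends the route.
- Stereochemistry: C7' (R) comes from (R)-citramalic acid, C5' (S) from a chiral phosphoric acid catalysed allenylboronate addition, and the E alkene from syn methylalumination followed by coupling with retention.

Key step: step 9

Assumption: the phosphoric acid is taken to follow its usual sense with allenylboronates (the R acid adds to the Re face of RCHO), so the S acid is specified for the Si-face addition that gives the 5S carbinol; any C5' epimer is removed as the diastereomeric lactone after step 5.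

**Route**

Step 1
Reactants: 1 (R)-citramalic acid
Product: 2 2-[(4R)-2,2,4-trimethyl-5-oxo-1,3-dioxolan-4-yl]acetic acid
Conditions: Me2C(OMe)2, TsOH·H2O (cat.), acetone, rt
Reagents that add atoms: 2,2-dimethoxypropane, COC(C)(C)OC
Why: Acid-catalysed acetal exchange (acetonide formation) should close the five-membered 1,3-dioxolan-4-one across the α-hydroxy acid pair and leave the β-carboxyl free, without touching the quaternary centre.

Step 2
Reactants: 2 2-[(4R)-2,2,4-trimethyl-5-oxo-1,3-dioxolan-4-yl]acetic acid
Product: 3 (5R)-5-(2-hydroxyethyl)-2,2,5-trimethyl-1,3-dioxolan-4-one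
Conditions: BH3·SMe2, THF, 0 °C → rt; MeOH quench, neutral work-up, used promptly
Reagents that add atoms: none
Why: Chemoselective borane reduction, in which the free acid is reduced through its acyloxyborane much faster than the dioxolanone ester, as is well precedented for the malic acid analogue.

Step 3
Reactants: 3 (5R)-5-(2-hydroxyethyl)-2,2,5-trimethyl-1,3-dioxolan-4-one
Product: 4 2-[(4R)-2,2,4-trimethyl-5-oxo-1,3-dioxolan-4-yl]acetaldehyde
Conditions: Dess–Martin periodinane, CH2Cl2, 0 °C → rt; crude aldehyde used at once
Reagents that add atoms: none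
Why: Dess–Martin oxidation stops at the aldehyde under non-aqueous, near-neutral conditions, and the carbon next to the CH2CHO group is quaternary, so no stereocentre can epimerise.

Step 4
Reactants: 4 2-[(4R)-2,2,4-trimethyl-5-oxo-1,3-dioxolan-4-yl]acetaldehyde; 5 allenylboronic acid pinacol ester
Product: 7 (5R)-5-[(2S)-2-hydroxypent-4-yn-1-yl]-2,2,5-trimethyl-1,3-dioxolan-4-one, via O-pinacolboryl ether 6 (not isolated)
Conditions: (S)-3,3'-bis(2,4,6-triisopropylphenyl)-1,1'-binaphthyl-2,2'-diyl hydrogen phosphate [(S)-TRIP, 10 mol %], 4 Å MS, toluene, −20 °C; aqueous work-up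
Reagents that add atoms: allenylboronic acid pinacol ester (5), C=C=CB1OC(C)(C)C(C)(C)O1
Why: Chiral phosphoric acid catalysed propargylboration (SE2' addition of the allenylboronate through a closed six-membered transition state, the acid hydrogen-bonded to a boronate oxygen) should deliver the propargyl group to the Si face of the aldehyde, so the new C5' carbinol centre (S) is set by the catalyst while the remote quaternary C7' exerts little bias, and γ-attack gives only the homopropargylic alcohol.

Step 5
Reactants: 7 (5R)-5-[(2S)-2-hydroxypent-4-yn-1-yl]-2,2,5-trimethyl-1,3-dioxolan-4-one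
Product: 8 (3R,5S)-3-hydroxy-3-methyl-5-(prop-2-yn-1-yl)oxolan-2-one
Conditions: TsOH·H2O (10 mol %), CH2Cl2, rt; chromatography
Reagents that add atoms: none
Why: Acid-catalysed translactonisation, in which the C5' hydroxyl attacks the dioxolanone carbonyl (5-exo-trig) and acetone is expelled, should give the γ-lactone with both centres unchanged, and any C5 epimer from step 4 is now a diastereomeric lactone that chromatography removes.

Step 6
Reactants: 8 (3R,5S)-3-hydroxy-3-methyl-5-(prop-2-yn-1-yl)oxolan-2-one
Product: 9 (3R,5S)-3-methyl-5-(prop-2-yn-1-yl)-3-(triethylsilyloxy)oxolan-2-one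
Conditions: Et3SiOTf, 2,6-lutidine, CH2Cl2, −78 → 0 °C
Reagents that add atoms: triethylsilyl trifluoromethanesulfonate, CC[Si](CC)(CC)OS(=O)(=O)C(F)(F)F
Why: Silylation of a hindered tertiary alcohol with a silyl triflate and a hindered base is standard, and the silyl ether prevents aluminium alkoxide formation in step 9 and shields the lactone carbonyl.

Step 7
Reactants: 10 7-hydroxy-8-methoxy-2H-chromen-2-one; 11 chloromethyl methyl sulfide
Product: 13 8-methoxy-7-[(methylsulfanyl)methoxy]-2H-chromen-2-one, via sodium phenoxide 12 (not isolated)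
Conditions: NaH, DMF, 0 °C; then MeSCH2Cl, NaI (cat.), 0 °C → rt
Reagents that add atoms: chloromethyl methyl sulfide (11), CSCCl
Why: Williamson-type O-alkylation of the acidic 7-hydroxycoumarin as its phenoxide with an α-chloro sulfide, accelerated by iodide exchange, should give the methylthiomethyl ether (an O,S-acetal).

Step 8
Reactants: 13 8-methoxy-7-[(methylsulfanyl)methoxy]-2H-chromen-2-one
Product: 14 7-(chloromethoxy)-8-methoxy-2H-chromen-2-one
Conditions: SO2Cl2 (1.0 equiv), CH2Cl2, −20 → 0 °C; volatiles removed in vacuo, used crude under argon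
Reagents that add atoms: sulfuryl chloride, O=S(=O)(Cl)Cl
Why: Chlorinolysis of an O,S-acetal, the established route to aryl chloromethyl ethers, relies on sulfur being chlorinated far faster than the arene or the electron-poor coumarin C3–C4 double bond, after which the chlorosulfonium ion collapses to the aryloxymethyl chloride.

Step 9
Reactants: 9 (3R,5S)-3-methyl-5-(prop-2-yn-1-yl)-3-(triethylsilyloxy)oxolan-2-one; 14 7-(chloromethoxy)-8-methoxy-2H-chromen-2-one; 15 trimethylaluminium
Product: 17 8-methoxy-7-{[(2E)-3-methyl-4-[(2S,4R)-4-methyl-5-oxo-4-(triethylsilyloxy)oxolan-2-yl]but-2-en-1-yl]oxy}-2H-chromen-2-one, via alkenyldimethylalane 16 (not isolated)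
Conditions: Me3Al (2.5 equiv), bis(cyclopentadienyl)zirconium dichloride Cp2ZrCl2 (20 mol %), H2O (1.0 equiv), CH2Cl2, −25 °C; then 14 (2.0 equiv) in CH2Cl2, −25 → 0 °C; aq. potassium sodium tartrate
Reagents that add atoms: trimethylaluminium (15), C[Al](C)C
Why: Cp2ZrCl2 and Me3Al form a methylzirconocene–aluminate that adds methyl and metal syn across the terminal alkyne of 9, methyl to C3' and metal (aluminium after exchange) to C2', which is the zirconium-catalysed methylalumination (Negishi carboalumination) in its water-accelerated low-temperature form and gives the (E)-alkenyldimethylalane 16. In the same flask 16 displaces chloride from the aluminium-activated, oxocarbenium-like aryloxymethyl chloride 14 with retention at the alkenyl carbon (SE2), forming C1'–C2'; the closest known reaction is the same one-flask sequence with chloromethyl methyl ether as the electrophile. No ring is closed and no stereocentre is created; the only stereo-element formed is the alkene, and syn addition plus retention places the C3' methyl cis to C1', which is the E isomer. The step needs regioselectivity (methyl to the internal carbon, secured by the unhindered terminal alkyne bearing only a CH2 substituent), alkenyl rather than methyl transfer from aluminium (the alkenyl ligand is the more nucleophilic one) and survival of two lactones (low temperature, the α-quaternary silyloxy carbon shielding the butyrolactone, the coumarin added only after the carbometalation). The excess of 14 absorbs residual Al–CH3 groups, and the cold tartrate quench limits Lewis-acid ionisation or Claisen shift of the new allyl aryl ether.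

Step 10
Reactants: 17 8-methoxy-7-{[(2E)-3-methyl-4-[(2S,4R)-4-methyl-5-oxo-4-(triethylsilyloxy)oxolan-2-yl]but-2-en-1-yl]oxy}-2H-chromen-2-one
Product: 18 7-{[(2E)-4-[(2S,4R)-4-hydroxy-4-methyl-5-oxooxolan-2-yl]-3-methylbut-2-en-1-yl]oxy}-8-methoxy-2H-chromen-2-one (CNP0356189.1)
Conditions: HF·pyridine, pyridine, THF, 0 °C → rt
Reagents that add atoms: none
Why: Fluoride-driven desilylation under buffered, non-basic conditions should free the tertiary alcohol while the butyrolactone, the coumarin and the allylic aryl ether stay intact.

**Compound list**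

1 | (R)-citramalic acid [(2R)-2-hydroxy-2-methylbutanedioic acid] | OC(=O)C[C@@](C)(O)C(=O)O | starting material
2 | 2-[(4R)-2,2,4-trimethyl-5-oxo-1,3-dioxolan-4-yl]acetic acid | OC(=O)C[C@@]1(C)OC(C)(C)OC1=O | intermediate
3 | (5R)-5-(2-hydroxyethyl)-2,2,5-trimethyl-1,3-dioxolan-4-one | OCC[C@@]1(C)OC(C)(C)OC1=O | intermediate
4 | 2-[(4R)-2,2,4-trimethyl-5-oxo-1,3-dioxolan-4-yl]acetaldehyde | O=CC[C@@]1(C)OC(C)(C)OC1=O | intermediate
5 | allenylboronic acid pinacol ester | C=C=CB1OC(C)(C)C(C)(C)O1 | starting material
6 | (5R)-2,2,5-trimethyl-5-[(2S)-2-[(4,4,5,5-tetramethyl-1,3,2-dioxaborolan-2-yl)oxy]pent-4-yn-1-yl]-1,3-dioxolan-4-one | C#CC[C@H](OB1OC(C)(C)C(C)(C)O1)C[C@@]1(C)OC(C)(C)OC1=O | intermediate (not isolated)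
7 | (5R)-5-[(2S)-2-hydroxypent-4-yn-1-yl]-2,2,5-trimethyl-1,3-dioxolan-4-one | C#CC[C@H](O)C[C@@]1(C)OC(C)(C)OC1=O | intermediate
8 | (3R,5S)-3-hydroxy-3-methyl-5-(prop-2-yn-1-yl)oxolan-2-one | C#CC[C@H]1C[C@@](C)(O)C(=O)O1 | intermediate
9 | (3R,5S)-3-methyl-5-(prop-2-yn-1-yl)-3-(triethylsilyloxy)oxolan-2-one | C#CC[C@H]1C[C@@](C)(O[Si](CC)(CC)CC)C(=O)O1 | intermediate
10 | 7-hydroxy-8-methoxy-2H-chromen-2-one (7-hydroxy-8-methoxycoumarin) | COc1c(O)ccc2ccc(=O)oc12 | starting material
11 | chloromethyl methyl sulfide | CSCCl | starting material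
12 | sodium 8-methoxy-2-oxo-2H-chromen-7-olate | COc1c([O-])ccc2ccc(=O)oc12.[Na+] | intermediate (not isolated)
13 | 8-methoxy-7-[(methylsulfanyl)methoxy]-2H-chromen-2-one | COc1c(OCSC)ccc2ccc(=O)oc12 | intermediate
14 | 7-(chloromethoxy)-8-methoxy-2H-chromen-2-one | COc1c(OCCl)ccc2ccc(=O)oc12 | intermediate
15 | trimethylaluminium | C[Al](C)C | starting material
16 | dimethyl[(1E)-2-methyl-3-[(2S,4R)-4-methyl-5-oxo-4-(triethylsilyloxy)oxolan-2-yl]prop-1-en-1-yl]alane | C[Al](C)/C=C(\C)C[C@H]1C[C@@](C)(O[Si](CC)(CC)CC)C(=O)O1 | intermediate (not isolated)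
17 | 8-methoxy-7-{[(2E)-3-methyl-4-[(2S,4R)-4-methyl-5-oxo-4-(triethylsilyloxy)oxolan-2-yl]but-2-en-1-yl]oxy}-2H-chromen-2-one | COc1c(OC/C=C(\C)C[C@H]2C[C@@](C)(O[Si](CC)(CC)CC)C(=O)O2)ccc2ccc(=O)oc12 | intermediate
18 | 7-{[(2E)-4-[(2S,4R)-4-hydroxy-4-methyl-5-oxooxolan-2-yl]-3-methylbut-2-en-1-yl]oxy}-8-methoxy-2H-chromen-2-one (CNP0356189.1) | COc1c(OC/C=C(\C)C[C@H]2C[C@@](C)(O)C(=O)O2)ccc2ccc(=O)oc12 | target

**Step count and risks**

Total step count: 10.
Longest linear sequence: 8 steps (steps 1–6, 9 and 10, from (R)-citramalic acid); steps 7 and 8 form the convergent branch.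

Steps most likely to fail:

1. Step 9. The coupling at the aryloxymethyl chloride may be sluggish or misdirected: methyl instead of alkenyl transfer from aluminium, Lewis-acid ionisation or Claisen shift of the new allyl aryl ether, or attack of Me3Al on a lactone carbonyl. The fallback sets out from 9 and 10. The same methylalumination is run, but the alkenylalane 16 is quenched with paraformaldehyde, a known trapping that gives E-3-methylalk-2-en-1-ols, to give (3R,5S)-5-[(2E)-4-hydroxy-2-methylbut-2-en-1-yl]-3-methyl-3-(triethylsilyloxy)oxolan-2-one F1. Mitsunobu etherification of this allylic alcohol with phenol 10 (PPh3, diisopropyl azodicarboxylate, THF, 0 °C) comes back to the route at 17. The coumarin then enters through a C–O bond, and 14 is not needed.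

2. Step 4. Facial selectivity of the catalysed propargylation may be poor, or the catalyst may be mismatched with the substrate, so that the C5' centre forms without useful control. The fallback sets out from 4. Barbier propargylation with propargyl bromide and Zn dust (THF, aq. NH4Cl) without reagent control gives (5R)-5-(2-hydroxypent-4-yn-1-yl)-2,2,5-trimethyl-1,3-dioxolan-4-one as both carbinol epimers F2. Lactonisation of the mixture under the conditions of step 5 and chromatographic separation of the diastereomeric lactones comes back to the route at 8. The epimer (3R,5R)-3-hydroxy-3-methyl-5-(prop-2-yn-1-yl)oxolan-2-one F3 is set aside. Stereocontrol is thus replaced by separation, which the fixed C7' centre makes possible.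

3. Step 2. The hydroxyethyl dioxolanone may translactonise prematurely with loss of acetone, a closure favoured by the fully substituted carbon, or borane may also reduce the dioxolanone carbonyl. The fallback sets out from 2. Thioesterification with ethanethiol (dicyclohexylcarbodiimide, DMAP, CH2Cl2) gives S-ethyl 2-[(4R)-2,2,4-trimethyl-5-oxo-1,3-dioxolan-4-yl]ethanethioate F4. Fukuyama reduction (Et3SiH, Pd/C, acetone, rt) converts it directly to the aldehyde and comes back to the route at 4. The free alcohol 3 and step 3 are bypassed.

**Further compounds**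

F1 | step 9 | (3R,5S)-5-[(2E)-4-hydroxy-2-methylbut-2-en-1-yl]-3-methyl-3-(triethylsilyloxy)oxolan-2-one | OC/C=C(\C)C[C@H]1C[C@@](C)(O[Si](CC)(CC)CC)C(=O)O1
F2 | step 4 | (5R)-5-(2-hydroxypent-4-yn-1-yl)-2,2,5-trimethyl-1,3-dioxolan-4-one, both carbinol epimers | C#CCC(O)C[C@@]1(C)OC(C)(C)OC1=O
F3 | step 4 | (3R,5R)-3-hydroxy-3-methyl-5-(prop-2-yn-1-yl)oxolan-2-one | C#CC[C@@H]1C[C@@](C)(O)C(=O)O1
F4 | step 2 | S-ethyl 2-[(4R)-2,2,4-trimethyl-5-oxo-1,3-dioxolan-4-yl]ethanethioate | CCSC(=O)C[C@@]1(C)OC(C)(C)OC1=O
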